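**Strategy**

Everything rests on cutting ring A of the 7-methoxyflavone unit into a squarate and a furan. Its contiguous carbons C5 (OH), C6 (OAr), C7 (OMe) and C8 (H) are the four carbons of a half-reduced mixed squaric ester; C8a, C4a, O1 and the future C4 come from furan. In one operation a Stille coupling makes C8–C8a and thermal 4π opening/6π closure of the resulting 4-furylcyclobutenone makes C4a–C5, delivering ring A as a 4-hydroxybenzofuran with the diaryl ether, the methyl ether and the free 5-OH in place. The precursor is a racemic 4-chloro-3-methoxy-2-aryloxycyclobutenone whose aryl ring carries a tert-butyl ester, the handle for the apigenin unit.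

Key step: step 5

**Remarks on the chemistry**

- Flavone locants (O1, C2–C8a) refer to the 7-methoxyflavone unit; benzofuran intermediates carry benzofuran locants. Ar = 4-(tert-butoxycarbonyl)phenyl.
- The benzoate handle is a tert-butyl ester, not a methyl ester. It is inert to the lithium acetylide of step 8 and is removed with acid in step 10, so no hydroxide meets the finished pyranone. The skeleton of the key-step precursor is unchanged.
- Assumption: 1-[2,4-bis(benzyloxy)-6-hydroxyphenyl]ethan-1-one (22) is purchased; if not, it is one benzylation away from 2,4,6-trihydroxyacetophenone.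
- Compounds 6 and 8 ionise easily at C4 and should be kept away from acid and moisture and used promptly.

**Route**

Step 1
Reactants: 1 squaric acid
Product: 2 squaric dichloride (3,4-dichlorocyclobut-3-ene-1,2-dione)
Conditions: (COCl)2, DMF (cat.), CH2Cl2, reflux
Reagents that add atoms: oxalyl chloride, O=C(Cl)C(Cl)=O
Why: Vilsmeier-type chlorination of the two vinylogous acid OH groups with oxalyl chloride and catalytic DMF, the standard preparation of this dichloride, driven by loss of CO, CO2 and HCl.

Step 2
Reactants: 2 squaric dichloride, 3 tert-butyl 4-hydroxybenzoate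
Product: 5 tert-butyl 4-[(2-methoxy-3,4-dioxocyclobut-1-en-1-yl)oxy]benzoate, via chloro methoxy squarate 4 (not isolated)
Conditions: MeOH (1.0 equiv), CH2Cl2, 0 °C → rt, evaporate; then 3, iPr2NEt, THF, −78 → 0 °C
Reagents that add atoms: methanol, CO
Why: Two successive addition–elimination (vinylogous acyl substitution) steps, in which the first methoxy group deactivates the ring enough to stop at monomethanolysis and the phenoxide of 3 then displaces chloride, by far the best leaving group of 4.

Step 3
Reactants: 5 tert-butyl 4-[(2-methoxy-3,4-dioxocyclobut-1-en-1-yl)oxy]benzoate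
Product: 6 racemic tert-butyl 4-[(3-hydroxy-2-methoxy-4-oxocyclobut-1-en-1-yl)oxy]benzoate
Conditions: LiAlH(OtBu)3 (1.05 equiv), THF, −78 °C; pH 7 buffer
Reagents that add atoms: none
Why: Regioselective 1,2-reduction of a squarate carbonyl with a bulky mild hydride, the known entry to 4-hydroxycyclobutenones: hydride should attack the carbonyl next to the small methoxy carbon, which is conjugated only with the weakly donating ester-bearing aryloxy oxygen and is therefore the more electrophilic and the less hindered, leaving the ketone beside the aryloxy carbon; the carbinol centre forms racemic, which is irrelevant because it becomes aromatic C8, and the tert-butyl ester is inert.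

Step 4
Reactants: 6 racemic tert-butyl 4-[(3-hydroxy-2-methoxy-4-oxocyclobut-1-en-1-yl)oxy]benzoate
Product: 8 racemic tert-butyl 4-[(3-chloro-2-methoxy-4-oxocyclobut-1-en-1-yl)oxy]benzoate, via mesylate 7 (not isolated)
Conditions: MsCl, Et3N, LiCl, THF, −20 → 0 °C; filter through a short silica pad, no aqueous work-up
Reagents that add atoms: methanesulfonyl chloride, CS(=O)(=O)Cl (atoms in 7 only); lithium chloride, [Li+].[Cl-]
Why: Mesylation and chloride displacement convert the allylic alcohol into the allylic chloride under nearly neutral conditions; even if the mesylate ionises, chloride return at C4 gives the conjugated and thermodynamically preferred chloride, and the non-aqueous work-up avoids hydrolytic loss of the aryloxy group.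

Step 5
Reactants: 8 racemic tert-butyl 4-[(3-chloro-2-methoxy-4-oxocyclobut-1-en-1-yl)oxy]benzoate, 9 2-(tributylstannyl)furan
Product: 13 tert-butyl 4-[(4-hydroxy-6-methoxy-1-benzofuran-5-yl)oxy]benzoate, via furylcyclobutenone 10 (not isolated), via dienylketene 11 (not isolated), via dienone tautomer 12 (not isolated)
Conditions: PdCl2(PhCN)2 (5 mol %), tri(2-furyl)phosphine (10 mol %), 1,4-dioxane, 50 °C; then 100 °C
Reagents that add atoms: none
Why: Zerovalent palladium, formed in situ from the divalent palladium precatalyst PdCl2(PhCN)2, tri(2-furyl)phosphine and the stannane, inserts into the allylic C–Cl bond of 8, and transmetalation with 9 followed by reductive elimination gives 10 (bond C8–C8a); at 100 °C 10 undergoes conrotatory 4π ring opening to dienylketene 11, whose ketene carbon closes onto furan C3 (bond C4a–C5) to give dienone 12, which enolises to the aromatic phenol 13. The closest known reaction type is the Stille coupling of 4-chlorocyclobutenones with aryl-, heteroaryl- and alkenylstannanes followed by thermal ring expansion of the 4-unsaturated cyclobutenones to phenols. Ring A is closed by a thermal disrotatory 6π electrocyclisation of the ketene–alkene–furan triene, not by an ionic cyclisation. No stereocenter is set, since the racemic CHCl carbon of 8 and C3a of 12 both end as sp2 carbons of ring A. The step needs coupling at the CHCl carbon and not at the other allyl terminus, which is secured because that terminus is fully substituted and coupling at CHCl keeps the methoxy enone conjugation; it also needs the furyl group to rotate inward, which is secured because ring opening is reversible and only the isomer with furyl cis to the ketene arm can cyclise, furan C3 being the only free ortho position. The order OH, OAr, OMe, H around ring A follows from the substitution of 8, because the ketone carbon becomes C5.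

Step 6
Reactants: 13 tert-butyl 4-[(4-hydroxy-6-methoxy-1-benzofuran-5-yl)oxy]benzoate
Product: 14 tert-butyl 4-{[4-(benzyloxy)-6-methoxy-1-benzofuran-5-yl]oxy}benzoate
Conditions: BnBr, K2CO3, DMF, rt
Reagents that add atoms: benzyl bromide, BrCc1ccccc1
Why: Williamson etherification of the phenol, which masks the future 5-OH so that only the oxygen freed from the furan can later close the pyranone.

Step 7
Reactants: 14 tert-butyl 4-{[4-(benzyloxy)-6-methoxy-1-benzofuran-5-yl]oxy}benzoate
Product: 16 tert-butyl 4-[2-(benzyloxy)-3-formyl-4-hydroxy-6-methoxyphenoxy]benzoate, via aryl formate 15 (not isolated)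
Conditions: O3 (to the end point), CH2Cl2/MeOH, −78 °C; Me2S, −78 °C → rt; then K2CO3 (cat.), MeOH, 0 °C
Reagents that add atoms: ozone, [O-][O+]=O
Why: Criegee ozonolysis of the electron-rich furan C2=C3 bond with reductive work-up leaves the aldehyde (future C4) on C3a and a formate on the former furan oxygen, and methanolysis of this labile aryl formate frees the phenol (future O1), while the benzene rings, the benzyl ether and the tert-butyl ester react far more slowly with a measured dose of ozone.

Step 8
Reactants: 16 tert-butyl 4-[2-(benzyloxy)-3-formyl-4-hydroxy-6-methoxyphenoxy]benzoate, 17 1-(benzyloxy)-4-ethynylbenzene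
Product: 18 racemic tert-butyl 4-(2-(benzyloxy)-3-{3-[4-(benzyloxy)phenyl]-1-hydroxyprop-2-yn-1-yl}-4-hydroxy-6-methoxyphenoxy)benzoate
Conditions: 17 (3.0 equiv), n-BuLi (2.9 equiv), THF, −78 °C; then 16, −78 → 0 °C; aqueous work-up
Reagents that add atoms: none
Why: 1,2-Addition of a lithium acetylide to the aldehyde, in which the first equivalent only deprotonates the phenol and the tert-butyl ester is inert; the new carbinol stereocenter forms racemic and is destroyed by the oxidation of step 9.

Step 9
Reactants: 18 racemic tert-butyl 4-(2-(benzyloxy)-3-{3-[4-(benzyloxy)phenyl]-1-hydroxyprop-2-yn-1-yl}-4-hydroxy-6-methoxyphenoxy)benzoate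
Product: 20 tert-butyl 4-({5-(benzyloxy)-2-[4-(benzyloxy)phenyl]-7-methoxy-4-oxo-4H-chromen-6-yl}oxy)benzoate, via ynone 19 (not isolated)
Conditions: MnO2 (activated, excess), CH2Cl2, rt; filter; then K2CO3, acetone, reflux
Reagents that add atoms: none
Why: MnO2 selectively oxidises the benzylic–propargylic alcohol to the ynone, and under aprotic carbonate conditions the free phenoxide adds to the alkyne terminus in a 6-endo-dig oxa-Michael closure to the 4-pyranone, the other ortho oxygen being blocked as its benzyl ether.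

Step 10
Reactants: 20 tert-butyl 4-({5-(benzyloxy)-2-[4-(benzyloxy)phenyl]-7-methoxy-4-oxo-4H-chromen-6-yl}oxy)benzoate
Product: 21 4-({5-(benzyloxy)-2-[4-(benzyloxy)phenyl]-7-methoxy-4-oxo-4H-chromen-6-yl}oxy)benzoic acid
Conditions: TFA/CH2Cl2 (1:4), 0 °C → rt
Reagents that add atoms: none
Why: Acidolysis of the tert-butyl ester with loss of 2-methylpropene, under which aryl benzyl ethers, the methyl ether and the pyranone should survive a short exposure.

Step 11
Reactants: 21 4-({5-(benzyloxy)-2-[4-(benzyloxy)phenyl]-7-methoxy-4-oxo-4H-chromen-6-yl}oxy)benzoic acid, 22 1-[2,4-bis(benzyloxy)-6-hydroxyphenyl]ethan-1-one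
Product: 23 2-acetyl-3,5-bis(benzyloxy)phenyl 4-({5-(benzyloxy)-2-[4-(benzyloxy)phenyl]-7-methoxy-4-oxo-4H-chromen-6-yl}oxy)benzoate
Conditions: EDC·HCl, DMAP, CH2Cl2, rt
Reagents that add atoms: none
Why: Steglich esterification (carbodiimide activation with DMAP acyl transfer) of the chelated acetophenone phenol, the usual way to a Baker–Venkataraman substrate.

Step 12
Reactants: 23 2-acetyl-3,5-bis(benzyloxy)phenyl 4-({5-(benzyloxy)-2-[4-(benzyloxy)phenyl]-7-methoxy-4-oxo-4H-chromen-6-yl}oxy)benzoate
Product: 25 5-(benzyloxy)-2-[4-(benzyloxy)phenyl]-6-{4-[5,7-bis(benzyloxy)-4-oxo-4H-chromen-2-yl]phenoxy}-7-methoxy-4H-chromen-4-one, via diketone 24 (not isolated)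
Conditions: LiHMDS (3 equiv), THF, −78 → −10 °C; aqueous work-up; then p-TsOH·H2O (cat.), toluene, 90 °C
Reagents that add atoms: none
Why: Baker–Venkataraman rearrangement, in which the lithium enolate of the acetyl group attacks the neighbouring aryl ester intramolecularly to give the 1,3-diketone, followed by acid-catalysed cyclodehydration of the phenol onto the distal carbonyl to form the second 4-pyranone.

Step 13
Reactants: 25 5-(benzyloxy)-2-[4-(benzyloxy)phenyl]-6-{4-[5,7-bis(benzyloxy)-4-oxo-4H-chromen-2-yl]phenoxy}-7-methoxy-4H-chromen-4-one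
Product: 26 isocryptomerin
Conditions: H2 (1 atm), 10% Pd/C, THF/MeOH, rt
Reagents that add atoms: none
Why: Hydrogenolysis of the four benzyl aryl ethers over zerovalent palladium on carbon, which should leave the methyl ether, the diaryl ether and both flavone C2=C3 bonds intact if stopped after four equivalents of hydrogen are taken up.

**Compound list**

1 | squaric acid (3,4-dihydroxycyclobut-3-ene-1,2-dione) | O=c1c(O)c(O)c1=O | starting material
2 | squaric dichloride (3,4-dichlorocyclobut-3-ene-1,2-dione) | ClC1=C(Cl)C(=O)C1=O | intermediate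
3 | tert-butyl 4-hydroxybenzoate | CC(C)(C)OC(=O)c1ccc(O)cc1 | starting material
4 | 3-chloro-4-methoxycyclobut-3-ene-1,2-dione (chloro methoxy squarate) | COC1=C(Cl)C(=O)C1=O | intermediate
5 | tert-butyl 4-[(2-methoxy-3,4-dioxocyclobut-1-en-1-yl)oxy]benzoate (mixed squarate) | COC1=C(Oc2ccc(cc2)C(=O)OC(C)(C)C)C(=O)C1=O | intermediate
6 | racemic tert-butyl 4-[(3-hydroxy-2-methoxy-4-oxocyclobut-1-en-1-yl)oxy]benzoate | COC1=C(Oc2ccc(cc2)C(=O)OC(C)(C)C)C(=O)C1O | intermediate
7 | racemic tert-butyl 4-({2-methoxy-3-[(methylsulfonyl)oxy]-4-oxocyclobut-1-en-1-yl}oxy)benzoate (mesylate) | COC1=C(Oc2ccc(cc2)C(=O)OC(C)(C)C)C(=O)C1OS(C)(=O)=O | intermediate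
8 | racemic tert-butyl 4-[(3-chloro-2-methoxy-4-oxocyclobut-1-en-1-yl)oxy]benzoate, i.e. 4-chloro-3-methoxy-2-[4-(tert-butoxycarbonyl)phenoxy]cyclobut-2-en-1-one | COC1=C(Oc2ccc(cc2)C(=O)OC(C)(C)C)C(=O)C1Cl | intermediate
9 | 2-(tributylstannyl)furan | CCCC[Sn](CCCC)(CCCC)c1ccco1 | starting material
10 | racemic tert-butyl 4-{[3-(furan-2-yl)-2-methoxy-4-oxocyclobut-1-en-1-yl]oxy}benzoate (furylcyclobutenone) | COC1=C(Oc2ccc(cc2)C(=O)OC(C)(C)C)C(=O)C1c1ccco1 | intermediate
11 | tert-butyl 4-{[(3E)-4-(furan-2-yl)-3-methoxy-1-oxobuta-1,3-dien-2-yl]oxy}benzoate (dienylketene, furyl cis to the ketene arm) | O=C=C(Oc1ccc(cc1)C(=O)OC(C)(C)C)/C(OC)=C\c1ccco1 | intermediate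
12 | racemic tert-butyl 4-[(6-methoxy-4-oxo-3a,4-dihydro-1-benzofuran-5-yl)oxy]benzoate (dienone tautomer) | COC1=C(Oc2ccc(cc2)C(=O)OC(C)(C)C)C(=O)C2C=COC2=C1 | intermediate
13 | tert-butyl 4-[(4-hydroxy-6-methoxy-1-benzofuran-5-yl)oxy]benzoate | COc1cc2occc2c(O)c1Oc1ccc(cc1)C(=O)OC(C)(C)C | intermediate
14 | tert-butyl 4-{[4-(benzyloxy)-6-methoxy-1-benzofuran-5-yl]oxy}benzoate | COc1cc2occc2c(OCc2ccccc2)c1Oc1ccc(cc1)C(=O)OC(C)(C)C | intermediate
15 | tert-butyl 4-[2-(benzyloxy)-3-formyl-4-(formyloxy)-6-methoxyphenoxy]benzoate (aryl formate) | COc1cc(OC=O)c(C=O)c(OCc2ccccc2)c1Oc1ccc(cc1)C(=O)OC(C)(C)C | intermediate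
16 | tert-butyl 4-[2-(benzyloxy)-3-formyl-4-hydroxy-6-methoxyphenoxy]benzoate | COc1cc(O)c(C=O)c(OCc2ccccc2)c1Oc1ccc(cc1)C(=O)OC(C)(C)C | intermediate
17 | 1-(benzyloxy)-4-ethynylbenzene | C#Cc1ccc(OCc2ccccc2)cc1 | starting material
18 | racemic tert-butyl 4-(2-(benzyloxy)-3-{3-[4-(benzyloxy)phenyl]-1-hydroxyprop-2-yn-1-yl}-4-hydroxy-6-methoxyphenoxy)benzoate | COc1cc(O)c(C(O)C#Cc2ccc(OCc3ccccc3)cc2)c(OCc2ccccc2)c1Oc1ccc(cc1)C(=O)OC(C)(C)C | intermediate
19 | tert-butyl 4-(2-(benzyloxy)-3-{3-[4-(benzyloxy)phenyl]prop-2-ynoyl}-4-hydroxy-6-methoxyphenoxy)benzoate (ynone) | COc1cc(O)c(C(=O)C#Cc2ccc(OCc3ccccc3)cc2)c(OCc2ccccc2)c1Oc1ccc(cc1)C(=O)OC(C)(C)C | intermediate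
20 | tert-butyl 4-({5-(benzyloxy)-2-[4-(benzyloxy)phenyl]-7-methoxy-4-oxo-4H-chromen-6-yl}oxy)benzoate | COc1cc2oc(-c3ccc(OCc4ccccc4)cc3)cc(=O)c2c(OCc2ccccc2)c1Oc1ccc(cc1)C(=O)OC(C)(C)C | intermediate
21 | 4-({5-(benzyloxy)-2-[4-(benzyloxy)phenyl]-7-methoxy-4-oxo-4H-chromen-6-yl}oxy)benzoic acid | COc1cc2oc(-c3ccc(OCc4ccccc4)cc3)cc(=O)c2c(OCc2ccccc2)c1Oc1ccc(cc1)C(=O)O | intermediate
22 | 1-[2,4-bis(benzyloxy)-6-hydroxyphenyl]ethan-1-one | CC(=O)c1c(O)cc(OCc2ccccc2)cc1OCc1ccccc1 | starting material
23 | 2-acetyl-3,5-bis(benzyloxy)phenyl 4-({5-(benzyloxy)-2-[4-(benzyloxy)phenyl]-7-methoxy-4-oxo-4H-chromen-6-yl}oxy)benzoate | COc1cc2oc(-c3ccc(OCc4ccccc4)cc3)cc(=O)c2c(OCc2ccccc2)c1Oc1ccc(cc1)C(=O)Oc1cc(OCc2ccccc2)cc(OCc2ccccc2)c1C(C)=O | intermediate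
24 | 1-[2,4-bis(benzyloxy)-6-hydroxyphenyl]-3-[4-({5-(benzyloxy)-2-[4-(benzyloxy)phenyl]-7-methoxy-4-oxo-4H-chromen-6-yl}oxy)phenyl]propane-1,3-dione (diketone) | COc1cc2oc(-c3ccc(OCc4ccccc4)cc3)cc(=O)c2c(OCc2ccccc2)c1Oc1ccc(cc1)C(=O)CC(=O)c1c(O)cc(OCc2ccccc2)cc1OCc1ccccc1 | intermediate
25 | 5-(benzyloxy)-2-[4-(benzyloxy)phenyl]-6-{4-[5,7-bis(benzyloxy)-4-oxo-4H-chromen-2-yl]phenoxy}-7-methoxy-4H-chromen-4-one (tetra-O-benzyl isocryptomerin) | COc1cc2oc(-c3ccc(OCc4ccccc4)cc3)cc(=O)c2c(OCc2ccccc2)c1Oc1ccc(cc1)-c1cc(=O)c2c(OCc3ccccc3)cc(OCc3ccccc3)cc2o1 | intermediate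
26 | isocryptomerin | COc1cc2oc(-c3ccc(O)cc3)cc(=O)c2c(O)c1Oc1ccc(-c2cc(=O)c3c(O)cc(O)cc3o2)cc1 | target

**Count and risks**

Total step count: 13.
Longest linear sequence: 13 steps, from squaric acid 1 to isocryptomerin 26; compounds 3, 9, 17 and 22 are purchased.

The three steps most likely to fail:

Step 5 (key step). The stannane may be lost by protodestannylation before transmetalation, or the ketene may be consumed by dimerisation or by the product phenol because closure onto the aromatic furan, which costs its aromaticity, is slow. The fallback annulates ring A onto a non-aromatic enol ether and aromatises the furan afterwards. It sets out from chloride 8, which is coupled under the same palladium system with commercial tributyl(4,5-dihydrofuran-2-yl)stannane (CCCC[Sn](CCCC)(CCCC)C1=CCCO1) to give racemic tert-butyl 4-{[3-(4,5-dihydrofuran-2-yl)-2-methoxy-4-oxocyclobut-1-en-1-yl]oxy}benzoate F1, not isolated. Heating at 100 °C should turn it, by the same 4π opening and 6π closure, into tert-butyl 4-[(4-hydroxy-6-methoxy-2,3-dihydro-1-benzofuran-5-yl)oxy]benzoate F2. Benzylation (BnBr, K2CO3, DMF) gives tert-butyl 4-{[4-(benzyloxy)-6-methoxy-2,3-dihydro-1-benzofuran-5-yl]oxy}benzoate F3, and dehydrogenation with DDQ in dioxane at reflux brings the sequence back to the route at compound 14.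

Step 3. Hydride may be delivered to the wrong carbonyl, or may add in conjugate fashion with loss of aryloxide, so that the regioisomeric alcohol or a semisquarate forms. The fallback removes the regiochemical question by symmetry. It sets out from dichloride 2, which with two equivalents of phenol 3 and iPr2NEt gives di-tert-butyl 4,4'-[(3,4-dioxocyclobut-1-ene-1,2-diyl)bis(oxy)]dibenzoate F4. Reduction with LiAlH(OtBu)3 at −78 °C gives racemic di-tert-butyl 4,4'-[(3-hydroxy-4-oxocyclobut-1-ene-1,2-diyl)bis(oxy)]dibenzoate F5. In F5 only the aryloxy group β to the ketone, on the carbon next to the carbinol, can leave by addition–elimination, so vinylogous transesterification with methanol and catalytic Et3N at 0 °C should exchange exactly that group and release one equivalent of 3. This comes back to the route at compound 6.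

Step 4. The activated alcohol or the chloride may ionise at C4 and lose the aryloxy group on contact with moisture or silica, giving a semisquarate instead of a usable chloride. The fallback replaces the chloride by a more robust allylic ester as the palladium electrophile, with the same bonds formed afterwards. It sets out from alcohol 6, which is acetylated (Ac2O, pyridine, DMAP cat.) to racemic tert-butyl 4-{[3-(acetyloxy)-2-methoxy-4-oxocyclobut-1-en-1-yl]oxy}benzoate F6. This acetate is coupled with stannane 9 in a Stille coupling of an allylic acetate (Pd2(dba)3 as the zerovalent palladium source, tri(2-furyl)phosphine, LiCl, DMF, 50 °C) and then heated to 100 °C. The sequence passes through furylcyclobutenone 10 and comes back to the route at compound 13.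

**Further compounds**

F1 | step 5 | racemic tert-butyl 4-{[3-(4,5-dihydrofuran-2-yl)-2-methoxy-4-oxocyclobut-1-en-1-yl]oxy}benzoate | COC1=C(Oc2ccc(cc2)C(=O)OC(C)(C)C)C(=O)C1C1=CCCO1
F2 | step 5 | tert-butyl 4-[(4-hydroxy-6-methoxy-2,3-dihydro-1-benzofuran-5-yl)oxy]benzoate | COc1cc2OCCc2c(O)c1Oc1ccc(cc1)C(=O)OC(C)(C)C
F3 | step 5 | tert-butyl 4-{[4-(benzyloxy)-6-methoxy-2,3-dihydro-1-benzofuran-5-yl]oxy}benzoate | COc1cc2OCCc2c(OCc2ccccc2)c1Oc1ccc(cc1)C(=O)OC(C)(C)C
F4 | step 3 | di-tert-butyl 4,4'-[(3,4-dioxocyclobut-1-ene-1,2-diyl)bis(oxy)]dibenzoate | O=C1C(=O)C(Oc2ccc(cc2)C(=O)OC(C)(C)C)=C1Oc1ccc(cc1)C(=O)OC(C)(C)C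
F5 | step 3 | racemic di-tert-butyl 4,4'-[(3-hydroxy-4-oxocyclobut-1-ene-1,2-diyl)bis(oxy)]dibenzoate | OC1C(=O)C(Oc2ccc(cc2)C(=O)OC(C)(C)C)=C1Oc1ccc(cc1)C(=O)OC(C)(C)C
F6 | step 4 | racemic tert-butyl 4-{[3-(acetyloxy)-2-methoxy-4-oxocyclobut-1-en-1-yl]oxy}benzoate | CC(=O)OC1C(=O)C(Oc2ccc(cc2)C(=O)OC(C)(C)C)=C1OC
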